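## Retrosynthetic overview
1. Target 9 comes from the temporary δ-enol lactone 7. A phenethyl nucleophile substitutes at the lactone acyl carbon and the pyranone 4-oxygen leaves.
2. Lactone 7 is cut at two C–O bonds: the lactone C(acyl)–O bond and, before it, the ester C–O bond of enol ester 6, made by O-acylation of pyranone 4 with a chiral dienoyl azolium.
3. The C3–Cβ bond and the only stereocentre follow from the [3,3] shift of the O-bound adduct.
4. Pyranone 4 comes from 4-hydroxy-6-methyl-2-pyranone 1 and benzaldehyde 2 by vinylogous aldol condensation.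
5. Rings: the pyranone ring is bought with 1. The only ring made is the δ-lactone, formed in step 2 and opened in step 3.

Assumption: the sense of induction of the aminoindanol triazolium salt is taken by analogy with its 4-aryl dihydropyranone products. Both antipodes are sold, so the one that gives (4S)-7 is used; it is written here as the (5aS,10bR) salt.

## Route

Step 1
Reactants: 1 4-hydroxy-6-methyl-2H-pyran-2-one; 2 benzaldehyde
Product: 4 4-hydroxy-6-[(E)-2-phenylethenyl]-2H-pyran-2-one, via aldol adduct 3 (not isolated)
Conditions: LDA (2.4 equiv), THF, −78 °C; 2, −78 to 0 °C; 2 M HCl; crude 3, p-TsOH·H2O (10 mol %), toluene, reflux, Dean–Stark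
Reagents that add atoms: none
Why: Vinylogous aldol condensation: the O,C-dianion of 1 reacts with 2 only at its more basic C6-CH2 terminus, and acid-catalysed dehydration of the benzylic alcohol 3 gives the fully conjugated (E)-styryl group, so no stereocentre remains.

Step 2
Reactants: 4 4-hydroxy-6-[(E)-2-phenylethenyl]-2H-pyran-2-one; 5 (2E,4E)-5-phenylpenta-2,4-dienal
Product: 7 (4S)-4,7-bis[(E)-2-phenylethenyl]-3,4-dihydro-2H,5H-pyrano[4,3-b]pyran-2,5-dione, via enol ester 6 (not isolated)
Conditions: (5aS,10bR)-N-mesityl aminoindanol-triazolium BF4 (10 mol %), iPr2NEt (50 mol %), 3,3',5,5'-tetra-tert-butyldiphenoquinone (1.1 equiv), 4 Å MS, THF/toluene 1:1, 25 °C, dark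
Reagents that add atoms: none
Why: Proposed new method: the carbene-catalysed oxidative Coates–Claisen annulation, known for simple β-aryl or β-alkyl enals with stable cyclic enols, is extended to a 2,4-dienal and a 6-alkenyl-4-hydroxy-2-pyranone, a pairing not yet shown; the quinone oxidises the Breslow intermediate of 5 to the chiral dienoyl azolium, the enol oxygen of 4 attacks its carbonyl (first C–O bond; free ester 6 and its carbene-bound hemiketal equilibrate), the chair [3,3] shift of this O-bound adduct can reach only Cβ (Cδ is out of range, so no 1,6-adduct forms by this path) and delivers pyranone C3 to the face not covered by the indane wall, which sets (S), and the pyranone oxygen then closes the resulting acyl azolium (second C–O bond, δ-lactone ring) and frees the carbene; closest known reaction types are the NHC-catalysed enal/enol [3+3] annulation to dihydropyranones and the carbene-catalysed rearrangement of α,β-unsaturated enol esters.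

Step 3
Reactants: 7 (4S)-4,7-bis[(E)-2-phenylethenyl]-3,4-dihydro-2H,5H-pyrano[4,3-b]pyran-2,5-dione; 8 2-phenylethylmagnesium chloride
Product: 9 3-[(1E,3S)-5-oxo-1,7-diphenylhept-1-en-3-yl]-4-hydroxy-6-[(E)-2-phenylethenyl]-2H-pyran-2-one
Conditions: 8 (1.05 equiv, slow addition), THF, −78 °C, 1 h; 1 M HCl
Reagents that add atoms: none
Why: First stage of a Fujimoto–Belleau-type reaction: the non-conjugated enol-ester carbonyl of 7 (a vinylogous anhydride, leaving-group pKa about 5) is far more electrophilic than the conjugated pyranone carbonyl, so one equivalent of Grignard reagent gives the ketone as its magnesium pyranonate (in equilibrium with the cyclic hemiketalate, which shields the new ketone), and the stereocentre, β to the reacting carbonyl, is untouched.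

## Compound list
1 | 4-hydroxy-6-methyl-2H-pyran-2-one | Cc1cc(O)cc(=O)o1 | starting material
2 | benzaldehyde | O=Cc1ccccc1 | starting material
3 | 4-hydroxy-6-(2-hydroxy-2-phenylethyl)-2H-pyran-2-one (racemic) | O=c1cc(O)cc(CC(O)c2ccccc2)o1 | intermediate
4 | 4-hydroxy-6-[(E)-2-phenylethenyl]-2H-pyran-2-one | O=c1cc(O)cc(/C=C/c2ccccc2)o1 | intermediate
5 | (2E,4E)-5-phenylpenta-2,4-dienal | O=C/C=C/C=C/c1ccccc1 | starting material
6 | 2-oxo-6-[(E)-2-phenylethenyl]-2H-pyran-4-yl (2E,4E)-5-phenylpenta-2,4-dienoate | O=C(/C=C/C=C/c1ccccc1)Oc1cc(/C=C/c2ccccc2)oc(=O)c1 | intermediate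
7 | (4S)-4,7-bis[(E)-2-phenylethenyl]-3,4-dihydro-2H,5H-pyrano[4,3-b]pyran-2,5-dione | O=C1C[C@@H](/C=C/c2ccccc2)c2c(O1)cc(/C=C/c1ccccc1)oc2=O | intermediate
8 | 2-phenylethylmagnesium chloride | Cl[Mg]CCc1ccccc1 | starting material
9 | 3-[(1E,3S)-5-oxo-1,7-diphenylhept-1-en-3-yl]-4-hydroxy-6-[(E)-2-phenylethenyl]-2H-pyran-2-one | O=C(CCc1ccccc1)C[C@@H](/C=C/c1ccccc1)c1c(O)cc(/C=C/c2ccccc2)oc1=O | target

Total steps: 3. Longest linear sequence: 3 (1 → 4 → 7 → 9).

## Steps most likely to fail

**Risk 1, step 2 (the new step).**
- What can go wrong: the pyranonate may add 1,6 to the dienoyl azolium, ester 6 may drain into the 3-dienoyl pyranone by an O-to-C acyl shift, or the ee may be low.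
- Fallback (known chemistry): it sets out from 4 and comes back at 9, which makes step 3 unnecessary.
- 4-Phenylbutan-2-one and cinnamaldehyde are condensed with pyrrolidine/AcOH to (4E,6E)-1,7-diphenylhepta-4,6-dien-3-one F1.
- Pyranone 4 is then added to F1 by the primary-amine iminium-catalysed Michael addition used for warfarin. Conditions are (S,S)-1,2-diphenylethane-1,2-diamine (10 mol %), AcOH, THF, rt, with the antipode that gives (S)-warfarin. This gives 9 directly.

**Risk 2, step 3.**
- What can go wrong: a second addition to the new ketone, attack on the pyranone ring, or enolisation of the lactone.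
- Fallback: it sets out from 7 and comes back at 9.
- The activated lactone is opened with MeONHMe·HCl and iPr2NEt in CH2Cl2 to (3S,4E)-3-{4-hydroxy-2-oxo-6-[(E)-2-phenylethenyl]-2H-pyran-3-yl}-N-methoxy-N-methyl-5-phenylpent-4-enamide F2.
- The chelated adduct of F2 with excess 8 (3.2 equiv, THF, 0 °C) cannot over-add, and it gives 9 on acid quench.

**Risk 3, step 1.**
- What can go wrong: the dianion is poorly soluble, and conversion or dehydration may be poor.
- Fallback: it sets out from 1 and comes back at 4.
- O-Methylation of 1 (Me2SO4, K2CO3, acetone) gives 4-methoxy-6-methyl-2H-pyran-2-one F3.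
- Mg(OMe)2-mediated condensation of F3 with 2 in MeOH gives 4-methoxy-6-[(E)-2-phenylethenyl]-2H-pyran-2-one F4.
- Nucleophilic demethylation of this vinylogous ester (LiI, pyridine, reflux, then HCl) gives 4.

## Further compounds
F1 | step 2 | (4E,6E)-1,7-diphenylhepta-4,6-dien-3-one | O=C(CCc1ccccc1)/C=C/C=C/c1ccccc1
F2 | step 3 | (3S,4E)-3-{4-hydroxy-2-oxo-6-[(E)-2-phenylethenyl]-2H-pyran-3-yl}-N-methoxy-N-methyl-5-phenylpent-4-enamide | CON(C)C(=O)C[C@@H](/C=C/c1ccccc1)c1c(O)cc(/C=C/c2ccccc2)oc1=O
F3 | step 1 | 4-methoxy-6-methyl-2H-pyran-2-one | COc1cc(C)oc(=O)c1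
F4 | step 1 | 4-methoxy-6-[(E)-2-phenylethenyl]-2H-pyran-2-one | COc1cc(/C=C/c2ccccc2)oc(=O)c1
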